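## Analysis of the target

The target 21 is a (2S)-flavanone: ring A is a phloroglucinol-type benzene ring with free hydroxyls at C5 and C7, ring C is the 2,3-dihydropyran-4-one with the ketone at C4, and ring B is a 4-hydroxyphenyl group on C2. C6, the ring A carbon between the two hydroxyls, carries a (1E,3S)-3,7-dimethylocta-1,6-dienyl chain with an E double bond conjugated to ring A, an allylic methyl-bearing stereocentre at C3'' and a remote trisubstituted alkene. The two stereocentres, C2 and C3'', are separated by ring A and cannot influence each other, so each must be set or bought on its own with absolute control. C2 is the fragile one: it is benzylic, bound to O1 and β to the ketone, so base opens ring C to the 2'-hydroxychalcone by retro-oxa-Michael reaction and strong Lewis acids can ionise the C2–O1 bond; either event erases the configuration. The chain is acid-sensitive, because the styrene-type double bond on the very electron-rich ring A and the trisubstituted alkene protonate and cyclise onto the flanking phenols, and its allylic stereocentre is lost if the double bond migrates. The synthesis is hard because the chain must go to C6 and not C8, C2 must be made enantioselectively in a ring that opens easily, and three phenols must be freed at the end without acid, strong base or strong Lewis acid. The strategy rests on one feature of ring C: C2 is a benzylic carbon bound to O1 and C3 is the α-carbon of the C4 ketone, so the C2–C3 bond can be made by insertion of a carbenoid centred on C3 into a C–H bond of a 4-oxybenzyl ether on O1, whose benzylic carbon and aryl group then become C2 and ring B.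

## Retrosynthetic reasoning

**Unmasking the phenols (21 from 20).** The last operation has to be the gentlest of the whole route, because both stereocentres and the acid-labile diene are present. Aryl acetates fit: they come off by buffered solvolysis, with neither acid nor strong base. The immediate precursor is therefore triacetate 20.

**C6–C1'' (20 from 18 and 19).** The bond between ring A and the chain is an sp2–sp2 bond to a 1-alkene that can be bought enantiopure with C3'' already in place, namely 19. Cutting here, and not inside the chain, means the chain stereocentre never has to be made. The forward Mizoroki–Heck reaction must arylate the terminal carbon of 19, give the E alkene, ignore the trisubstituted alkene and not let a palladium hydride walk through C3''. The cut is made late so that every acidic or Lewis-acidic operation lies before the diene exists. Acetates on O5 and O7 make bromide 18 less electron-rich and keep phenoxides, which would open ring C, out of the basic coupling medium.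

**Protecting-group exchange (18 from 16 from 15).** The groups that suit the carbenoid step are not those that suit the coupling, so one exchange is accepted: 15 is stripped to triol 16 and 16 is acetylated with 17. The choice in 15 follows from what can be removed without endangering C2. O5 must carry a group with no easily attacked C–H bond near the carbenoid, so it is a methyl ether; this one methyl ether lies peri to the C4 carbonyl and can be cleaved at low temperature through a boron chelate. O7 and O4' have no such help. A methyl ether there would need forcing Lewis-acid demethylation after C2 is set, so both are methoxymethyl acetals, which a boron Lewis acid cleaves at low temperature through their distal oxygens.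

**C2–C3 (15 from 14).** This is the strategic cut. Breaking C2–C3 turns ring B and C2 into the benzyl-type ether on O1 of an aryl diazomethyl ketone 14, so the O1 protecting group is the source of C2 and ring B, and ring C and the C2 stereocentre arise in one catalytic step. Other cuts in ring C (O1–C2, O1–C8a, C4–C4a) would need a separate asymmetric step to make C2 and then a ring closure. The forward reaction has to pick the doubly activated benzylic C–H bond over the ether oxygens and distinguish its two enantiotopic hydrogens.

**Diazo group (14 from 10 with 11 and 12).** The diazomethyl ketone is taken back to the methyl ketone 10. Activation of the methyl group as its trifluoroacetyl derivative 13 with 11, followed by diazo transfer from 12, installs the diazo group directly on the ketone. No carboxylic acid has to be activated and no volatile diazoalkane is handled, and the conditions tolerate the acetals and the aryl bromide.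

**Ring A substituents (10 from 8 from 6, with 9 and 7).** The O5 methyl group is put on last (9), and bromine (7) is introduced while O5 is still a free hydroxyl hydrogen-bonded to the ketone. That hydroxyl steers the halogen to its ortho position, the carbon between O5 and O7, which is C6 of the flavanone. A route that placed bromine between two identical ethers from the start would fix the halogen position by symmetry, but it would make O5 and O7 carry the same group; a group removable from O7 without forcing conditions would then not be inert toward the carbenoid at O5.

**Ether bonds of ring A (6 from 3 and 5; 3 from 1 and 2; 5 from 4).** Phenol differentiation uses the intrinsic order of reactivity of 1. The 4-hydroxyl is the only one not hydrogen-bonded to the acetyl group and is acetalised first with 2, giving 3. The two remaining hydroxyls of 3 are equivalent, so one Mitsunobu etherification with benzylic alcohol 5 (from aldehyde 4 by reduction) gives 6 as a single regioisomer. The hydroxyl left over, the future O5, is then locked in the hydrogen bond to the ketone.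

## Alternatives that were turned down

**Alternative 1:** Disconnection of O1–C8a. In the forward direction an open-chain (S)-benzylic alcohol would be joined to a bromide at C8a by palladium-catalysed intramolecular C–O coupling with a bulky biaryl dialkylphosphine. This would close ring C and give (2S)-4-[(tert-butyldimethylsilyl)oxy]-6-[(1E,3S)-3,7-dimethylocta-1,6-dien-1-yl]-5,7-bis(methoxymethoxy)-2-[4-(methoxymethoxy)phenyl]-3,4-dihydro-2H-chromene A1. The configuration at C4 of A1 is of no consequence and is left undefined.
- For it: C2 would be made beforehand by well-understood asymmetric carbonyl chemistry, and the C2–O bond is never broken in the ring closure. On the security of the C2 configuration this alternative is stronger than the chosen route, which relies on a catalyst–substrate pairing that has not been tested.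
- Against it: C4 must be carried as a silyl-protected alcohol, so desilylation and oxidation follow the ring closure. The three acetals of A1 must then be removed with acid while the acid-labile styrene is already present. The bromide is electron-rich and ortho-substituted, which slows oxidative addition. The secondary palladium alkoxide can undergo β-hydride elimination instead of C–O reductive elimination. The open-chain precursor needs several C–C bond formations on a pentasubstituted arene.
- Comparison: the chosen strategy makes C2–C3 with C4 already a ketone, brings in the chain after all acid steps, and reaches its key step in fewer operations than A1 would need; it pays for this with a less precedented enantioselective step.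

**Alternative 2:** Disconnection of O1–C2 and C3–C4. A salicylaldehyde and a cinnamaldehyde would be combined by a chiral secondary amine (iminium-ion oxa-Michael addition, then enamine aldol condensation). The product would be (2R)-6-bromo-5,7-dimethoxy-2-[4-(pivaloyloxy)phenyl]-2H-chromene-3-carbaldehyde A2. In A2 the descriptor is R only because the C3 substituent outranks the aryl group; the arrangement in space is that of the target.
- For it: two bonds and the stereocentre are formed in one metal-free step from simple aldehydes, with good precedent for high enantioselectivity on simple salicylaldehydes and no diazo chemistry. On precedent for the enantioselective ring closure it is as strong as or stronger than the chosen route.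
- Against it: A2 has the wrong oxidation pattern. C3 carries a formyl carbon that the target lacks and C4 is an sp2 CH, not a ketone, so a decarbonylation and a net oxygenation of C4 are needed, four or five steps next to a labile stereocentre. 2H-Chromenes can racemise by reversible electrocyclic ring opening. The required salicylaldehyde is di-ortho-substituted and electron-rich, which slows the aldol condensation. The methyl ethers of A2 at O5 and O7 would need forcing Lewis-acid cleavage after C2 is set.
- Comparison: the chosen strategy delivers CH2 at C3 and the ketone at C4 directly, and carries protecting groups that come off at low temperature, whereas A2 is several redox steps away from a flavanone.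

**Alternative 3:** Ring A is built last by Danheiser benzannulation. Irradiation of a diazomethyl ketone attached to a chiral dihydropyranone would give a vinylketene by Wolff rearrangement. This would combine with a silyloxyalkyne carrying the chain by (2+2) cycloaddition, four-electron ring opening of the cyclobutenone and six-electron ring closure. The product would be (2S)-2-{4-[(tert-butyldimethylsilyl)oxy]phenyl}-6-[(1E,3S)-3,7-dimethylocta-1,6-dien-1-yl]-5-hydroxy-7-[(triisopropylsilyl)oxy]-2,3-dihydro-4H-chromen-4-one A3. From A3 only two desilylations would remain to reach 21.
- For it: it is the most convergent plan. The substitution pattern of ring A in A3 is fixed by the mechanism, so there is no halogenation-regiochemistry question and no Heck reaction, and the two silyl ethers of A3 come off with fluoride. On these three points it is stronger than the chosen route.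
- Against it: both partners are demanding. The dihydropyranone must be enantioenriched and carry a diazoketone, and its C2 is prone to retro-oxa-Michael opening under thermal or photochemical stress. The silyloxyalkyne is conjugated to the E alkene of the chain, so the enyne can photoisomerise or undergo its own cycloadditions with the ketene. The cascade to A3 is run in the presence of the whole diene chain. Making the two partners would take more steps than the entire chosen route.
- Comparison: the chosen strategy starts from commodity aromatics, keeps the chain away from all reactive intermediates, and concentrates its risk in one catalytic step on a simple substrate, while the route to A3 spreads its risk over two difficult fragments and a photochemical cascade.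

Key step: step 7

Assumption: the sense of induction of Rh2(PTTL)4 on this substrate has to be assigned on 15; the catalyst is defined as the enantiomer that gives the 2S product.

## Route

**Step 1**
Reactants: 1 1-(2,4,6-trihydroxyphenyl)ethan-1-one (dried); 2 chloromethyl methyl ether
Product: 3 1-[2,6-dihydroxy-4-(methoxymethoxy)phenyl]ethan-1-one
Conditions: MOMCl (1.0 equiv), i-Pr2NEt (1.2 equiv), THF, 0 °C to rt
Reagents that add atoms: chloromethyl methyl ether (2), COCCl
Why: Selective O-alkylation (acetal formation): the 4-hydroxyl is the only one not hydrogen-bonded to the acetyl carbonyl and is the most acidic, so with one equivalent of chloride and a hindered amine it should react first; over-alkylated material is removed by chromatography.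

**Step 2**
Reactants: 4 4-(methoxymethoxy)benzaldehyde
Product: 5 [4-(methoxymethoxy)phenyl]methanol
Conditions: NaBH4, MeOH, 0 °C
Reagents that add atoms: none
Why: Borohydride reduction of an aromatic aldehyde; the acetal is inert to hydride and to the mildly basic medium.

**Step 3**
Reactants: 3 1-[2,6-dihydroxy-4-(methoxymethoxy)phenyl]ethan-1-one; 5 [4-(methoxymethoxy)phenyl]methanol
Product: 6 1-[2-hydroxy-4-(methoxymethoxy)-6-{[4-(methoxymethoxy)phenyl]methoxy}phenyl]ethan-1-one
Conditions: PPh3, DIAD, THF, 0 °C to rt (5, 1.0 equiv)
Reagents that add atoms: [4-(methoxymethoxy)phenyl]methanol (5), COCOc1ccc(CO)cc1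
Why: Mitsunobu etherification under neutral conditions: the two phenols of 3 are equivalent, so mono-alkylation can give only one regioisomer, and the remaining hydroxyl, then locked in the hydrogen bond to the ketone, should react much more slowly. This ether carbon and its aryl group are the future C2 and ring B.

**Step 4**
Reactants: 6 1-[2-hydroxy-4-(methoxymethoxy)-6-{[4-(methoxymethoxy)phenyl]methoxy}phenyl]ethan-1-one; 7 N-bromosuccinimide
Product: 8 1-[3-bromo-2-hydroxy-4-(methoxymethoxy)-6-{[4-(methoxymethoxy)phenyl]methoxy}phenyl]ethan-1-one
Conditions: NBS (1.0 equiv), i-Pr2NH (0.1 equiv), CH2Cl2, 0 °C, dark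
Reagents that add atoms: N-bromosuccinimide (7), O=C1CCC(=O)N1Br
Why: Electrophilic aromatic bromination; 2-hydroxy-4,6-dialkoxyaryl ketones are known to halogenate preferentially ortho to the chelated hydroxyl, and that position is also the less hindered of the two open ones (flanked by OH and the acetal, not by two ethers), with the amine-mediated protocol reinforcing ortho delivery. The brominated carbon is the future C6; ring B is far less activated than the trioxygenated ring A.

**Step 5**
Reactants: 8 1-[3-bromo-2-hydroxy-4-(methoxymethoxy)-6-{[4-(methoxymethoxy)phenyl]methoxy}phenyl]ethan-1-one; 9 iodomethane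
Product: 10 1-[3-bromo-2-methoxy-4-(methoxymethoxy)-6-{[4-(methoxymethoxy)phenyl]methoxy}phenyl]ethan-1-one
Conditions: MeI, K2CO3, DMF, 40 °C
Reagents that add atoms: iodomethane (9), CI
Why: Williamson methylation of the hindered, chelated phenol. Methyl is chosen for O5 because its primary C–H bonds are poor partners for the carbenoid and because a methyl ether peri to the C4 carbonyl can later be removed by chelation.

**Step 6**
Reactants: 10 1-[3-bromo-2-methoxy-4-(methoxymethoxy)-6-{[4-(methoxymethoxy)phenyl]methoxy}phenyl]ethan-1-one; 11 2,2,2-trifluoroethyl trifluoroacetate; 12 4-acetamidobenzenesulfonyl azide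
Product: 14 1-[3-bromo-2-methoxy-4-(methoxymethoxy)-6-{[4-(methoxymethoxy)phenyl]methoxy}phenyl]-2-diazoethan-1-one, via trifluoroacetylated ketone 13 (not isolated)
Conditions: LiN(SiMe3)2, THF, −78 °C; CF3CO2CH2CF3; aq. NH4Cl; then 12, Et3N, H2O (1 equiv), MeCN, rt
Reagents that add atoms: 4-acetamidobenzenesulfonyl azide (12), CC(=O)Nc1ccc(cc1)S(=O)(=O)N=[N+]=[N-] (supplies the two diazo nitrogens); 2,2,2-trifluoroethyl trifluoroacetate (11), FC(F)(F)COC(=O)C(F)(F)F (its trifluoroacetyl group is present only in 13)
Why: Detrifluoroacetylative diazo transfer: the lithium enolate of the methyl ketone undergoes Claisen acylation to diketone 13, whose enolate attacks the sulfonyl azide, and loss of the N-trifluoroacetyl sulfonamide leaves the diazomethyl ketone. The acetals, the benzylic ether and the aryl bromide are inert to the amide base at −78 °C.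

**Step 7**
Reactants: 14 1-[3-bromo-2-methoxy-4-(methoxymethoxy)-6-{[4-(methoxymethoxy)phenyl]methoxy}phenyl]-2-diazoethan-1-one
Product: 15 (2S)-6-bromo-5-methoxy-7-(methoxymethoxy)-2-[4-(methoxymethoxy)phenyl]-2,3-dihydro-4H-chromen-4-one
Conditions: Rh2(PTTL)4 (1 mol %, whichever enantiomer leads to 2S), CH2Cl2, 0 °C, slow addition of 14 (final 0.01 M)
Reagents that add atoms: none
Why: Rh2(PTTL)4, the tetrakis(N-phthaloyl-tert-leucinate) of the divalent rhodium dimer, decomposes the diazoketone with loss of N2 to an electrophilic carbenoid at the future C3, which inserts into one of the two benzylic C–H bonds of the ortho ArCH2O group through a concerted, asynchronous three-centre transition state (hydride-like shift to the carbenoid carbon with simultaneous C2–C3 bond formation). The closest known reaction type is the chiral dirhodium carboxylate-catalysed intramolecular C–H insertion of 2-alkoxyaryl diazomethyl ketones to 2-substituted chroman-4-ones, together with the related insertions of aryl diazoacetates into benzylic ether C–H bonds. Ring C closes as a six-membered ring by 1,6-insertion (carbenoid carbon, C4, C4a, C8a, O1, C2); a 1,5-insertion is not available because the fifth atom is O1. C2 is the only new stereocentre and is controlled by the catalyst: the four bulky carboxylate ligands wall in the axial carbenoid site so that the substrate can present only one of the two enantiotopic benzylic hydrogens, with the aryl group turned away from the ligands. The step needs chemoselectivity for C–H insertion over attack of the O1 or O5 lone pairs (five-membered oxonium ylide, then 1,2-shift of the benzyl or methyl group) and site selectivity over all other C–H bonds. The substrate secures this because the reacting C–H bond is activated twice (O1 and the 4-alkoxyphenyl ring both stabilise positive charge at C2), because O1 and O5 are vinylogous ester oxygens of low nucleophilicity whose ylide formation is reversible at 0 °C, because the O5 methyl group, the only other site within reach of a 1,6-insertion, offers primary C–H bonds activated by oxygen alone, and because the two acetals sit para to the acyl group and at the far end of ring B, out of reach. Slow addition at high dilution suppresses carbene dimerisation.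

**Step 8**
Reactants: 15 (2S)-6-bromo-5-methoxy-7-(methoxymethoxy)-2-[4-(methoxymethoxy)phenyl]-2,3-dihydro-4H-chromen-4-one
Product: 16 (2S)-6-bromo-5,7-dihydroxy-2-(4-hydroxyphenyl)-2,3-dihydro-4H-chromen-4-one
Conditions: BCl3 (6 equiv), CH2Cl2, −78 to 0 °C; MeOH, then aq. NaHCO3
Reagents that add atoms: none
Why: BCl3 should cleave the two acetals through their basic distal oxygens at −78 °C and, on warming, the peri methyl ether through the six-membered boron chelate between the C4 carbonyl and O5 (chelation-assisted dealkylation). O1 is a vinylogous ester oxygen of low basicity and ring B carries only a weakly donating O–B group once its acetal is gone, so ionisation of C2–O1 is not expected at these temperatures and C2 should be retained.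

**Step 9**
Reactants: 16 (2S)-6-bromo-5,7-dihydroxy-2-(4-hydroxyphenyl)-2,3-dihydro-4H-chromen-4-one; 17 acetic anhydride
Product: 18 (2S)-2-[4-(acetyloxy)phenyl]-6-bromo-4-oxo-3,4-dihydro-2H-chromene-5,7-diyl diacetate
Conditions: Ac2O, pyridine, DMAP (cat.), CH2Cl2, 0 °C to rt
Reagents that add atoms: acetic anhydride (17), CC(=O)OC(C)=O
Why: O-Acetylation with nucleophilic catalysis; the catalyst is needed for the chelated, bromine-flanked 5-hydroxyl. The acetates lower the electron density of ring A for oxidative addition, keep phenoxides (which trigger ring C opening) out of the next step, and can be removed at the end without acid.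

**Step 10**
Reactants: 18 (2S)-2-[4-(acetyloxy)phenyl]-6-bromo-4-oxo-3,4-dihydro-2H-chromene-5,7-diyl diacetate; 19 (3S)-3,7-dimethylocta-1,6-diene ((S)-β-citronellene)
Product: 20 (2S)-2-[4-(acetyloxy)phenyl]-6-[(1E,3S)-3,7-dimethylocta-1,6-dien-1-yl]-4-oxo-3,4-dihydro-2H-chromene-5,7-diyl diacetate
Conditions: Pd2(dba)3 (2.5 mol %), [HP(t-Bu)3]BF4 (10 mol %), Cy2NMe (1.5 equiv), 19 (3 equiv), 1,4-dioxane, 70 °C
Reagents that add atoms: (3S)-3,7-dimethylocta-1,6-diene (19), CC(C)=CCC[C@H](C)C=C
Why: Mizoroki–Heck reaction: the hindered bromide adds oxidatively to zerovalent palladium carrying the bulky, electron-rich P(t-Bu)3, the monosubstituted alkene inserts with the aryl group going to the terminal carbon, and syn β-hydride elimination toward the benzylic side should give the conjugated E alkene. The trisubstituted alkene is too hindered to insert, the hindered amine removes HBr quickly so that palladium hydride has little time to re-add, and no bond to C3'' or C2 is made or broken.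

**Step 11**
Reactants: 20 (2S)-2-[4-(acetyloxy)phenyl]-6-[(1E,3S)-3,7-dimethylocta-1,6-dien-1-yl]-4-oxo-3,4-dihydro-2H-chromene-5,7-diyl diacetate
Product: 21 (2S)-6-[(1E,3S)-3,7-dimethylocta-1,6-dien-1-yl]-5,7-dihydroxy-2-(4-hydroxyphenyl)-2,3-dihydro-4H-chromen-4-one
Conditions: NH4OAc (10 equiv), MeOH–H2O 4:1, rt
Reagents that add atoms: none
Why: Buffered solvolysis of aryl acetates near neutrality; it avoids acid (electron-rich styrene, trisubstituted alkene) and strong base (retro-oxa-Michael opening of ring C), so both stereocentres and the diene should survive.

## Compound list

1 | 1-(2,4,6-trihydroxyphenyl)ethan-1-one | CC(=O)c1c(O)cc(O)cc1O | starting material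
2 | chloromethyl methyl ether | COCCl | starting material
3 | 1-[2,6-dihydroxy-4-(methoxymethoxy)phenyl]ethan-1-one | CC(=O)c1c(O)cc(OCOC)cc1O | intermediate
4 | 4-(methoxymethoxy)benzaldehyde | COCOc1ccc(C=O)cc1 | starting material
5 | [4-(methoxymethoxy)phenyl]methanol | COCOc1ccc(CO)cc1 | intermediate
6 | 1-[2-hydroxy-4-(methoxymethoxy)-6-{[4-(methoxymethoxy)phenyl]methoxy}phenyl]ethan-1-one | CC(=O)c1c(O)cc(OCOC)cc1OCc1ccc(OCOC)cc1 | intermediate
7 | N-bromosuccinimide | O=C1CCC(=O)N1Br | starting material
8 | 1-[3-bromo-2-hydroxy-4-(methoxymethoxy)-6-{[4-(methoxymethoxy)phenyl]methoxy}phenyl]ethan-1-one | CC(=O)c1c(O)c(Br)c(OCOC)cc1OCc1ccc(OCOC)cc1 | intermediate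
9 | iodomethane | CI | starting material
10 | 1-[3-bromo-2-methoxy-4-(methoxymethoxy)-6-{[4-(methoxymethoxy)phenyl]methoxy}phenyl]ethan-1-one | CC(=O)c1c(OC)c(Br)c(OCOC)cc1OCc1ccc(OCOC)cc1 | intermediate
11 | 2,2,2-trifluoroethyl trifluoroacetate | FC(F)(F)COC(=O)C(F)(F)F | starting material
12 | 4-acetamidobenzenesulfonyl azide | CC(=O)Nc1ccc(cc1)S(=O)(=O)N=[N+]=[N-] | starting material
13 | 1-[3-bromo-2-methoxy-4-(methoxymethoxy)-6-{[4-(methoxymethoxy)phenyl]methoxy}phenyl]-4,4,4-trifluorobutane-1,3-dione | O=C(CC(=O)C(F)(F)F)c1c(OC)c(Br)c(OCOC)cc1OCc1ccc(OCOC)cc1 | intermediate
14 | 1-[3-bromo-2-methoxy-4-(methoxymethoxy)-6-{[4-(methoxymethoxy)phenyl]methoxy}phenyl]-2-diazoethan-1-one | [N-]=[N+]=CC(=O)c1c(OC)c(Br)c(OCOC)cc1OCc1ccc(OCOC)cc1 | intermediate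
15 | (2S)-6-bromo-5-methoxy-7-(methoxymethoxy)-2-[4-(methoxymethoxy)phenyl]-2,3-dihydro-4H-chromen-4-one | COCOc1cc2c(c(OC)c1Br)C(=O)C[C@@H](c1ccc(OCOC)cc1)O2 | intermediate
16 | (2S)-6-bromo-5,7-dihydroxy-2-(4-hydroxyphenyl)-2,3-dihydro-4H-chromen-4-one | Oc1cc2c(c(O)c1Br)C(=O)C[C@@H](c1ccc(O)cc1)O2 | intermediate
17 | acetic anhydride | CC(=O)OC(C)=O | starting material
18 | (2S)-2-[4-(acetyloxy)phenyl]-6-bromo-4-oxo-3,4-dihydro-2H-chromene-5,7-diyl diacetate | CC(=O)Oc1cc2c(c(OC(C)=O)c1Br)C(=O)C[C@@H](c1ccc(OC(C)=O)cc1)O2 | intermediate
19 | (3S)-3,7-dimethylocta-1,6-diene ((S)-β-citronellene) | CC(C)=CCC[C@H](C)C=C | starting material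
20 | (2S)-2-[4-(acetyloxy)phenyl]-6-[(1E,3S)-3,7-dimethylocta-1,6-dien-1-yl]-4-oxo-3,4-dihydro-2H-chromene-5,7-diyl diacetate | CC(C)=CCC[C@H](C)/C=C/c1c(OC(C)=O)cc2c(c1OC(C)=O)C(=O)C[C@@H](c1ccc(OC(C)=O)cc1)O2 | intermediate
21 | (2S)-6-[(1E,3S)-3,7-dimethylocta-1,6-dien-1-yl]-5,7-dihydroxy-2-(4-hydroxyphenyl)-2,3-dihydro-4H-chromen-4-one | CC(C)=CCC[C@H](C)/C=C/c1c(O)cc2c(c1O)C(=O)C[C@@H](c1ccc(O)cc1)O2 | target

## Step count and least certain steps

Total step count: 11. Longest linear sequence: 10 steps (1 → 3 → 6 → 8 → 10 → 14 → 15 → 16 → 18 → 20 → 21); step 2 is a one-step side branch.

**Step 7 (key step).** Two things can go wrong. The O1 lone pair can add to the carbenoid and the resulting five-membered oxonium ylide can undergo 1,2-benzyl shift, giving ring contraction instead of C–H insertion. The catalyst may also discriminate poorly between the two enantiotopic benzylic hydrogens, since carbenoids from diazomethyl ketones carry no second stabilising group and are less selective than donor-substituted ones.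

The fallback sets C2 by asymmetric conjugate addition. It sets out from 3 and returns at 15. Condensation of 3 with N,N-dimethylformamide dimethyl acetal gives (2E)-3-(dimethylamino)-1-[2,6-dihydroxy-4-(methoxymethoxy)phenyl]prop-2-en-1-one F1, which closes in warm acetic acid to 5-hydroxy-7-(methoxymethoxy)-4H-chromen-4-one F2. Bromination ortho to the chelated hydroxyl with NBS gives 6-bromo-5-hydroxy-7-(methoxymethoxy)-4H-chromen-4-one F3, and methylation (MeI, K2CO3) gives 6-bromo-5-methoxy-7-(methoxymethoxy)-4H-chromen-4-one F4. Asymmetric 1,4-addition of commercial [4-(methoxymethoxy)phenyl]boronic acid to F4, catalysed by [Rh(OH)(cod)]2 (monovalent rhodium) with an atropisomeric bisphosphine of the enantiomer that leads to 2S, then delivers 15.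

**Step 10.** Oxidative addition and insertion at the di-ortho-substituted bromide may be slow, so that hydrodebromination wins. β-Hydride elimination toward C3'', or re-addition of palladium hydride, can move the double bond out of conjugation and erase the allylic stereocentre. Prolonged heating with amine may also open ring C and erode C2.

The fallback moves the regiochemical question to the cheap chain reagent. It sets out from 19 and returns at 20. Boryl-Heck reaction of 19 (B-chlorocatecholborane, Pd2(dba)3 with a bulky phosphine, Et3N) gives 2-[(1E,3S)-3,7-dimethylocta-1,6-dien-1-yl]-2H-1,3,2-benzodioxaborole F5. Transesterification of F5 with pinacol in the same flask gives 2-[(1E,3S)-3,7-dimethylocta-1,6-dien-1-yl]-4,4,5,5-tetramethyl-1,3,2-dioxaborolane F6, which can be purified and checked for isomeric purity. Suzuki–Miyaura coupling of F6 with 18 (Pd(OAc)2, SPhos, anhydrous K3PO4, toluene, 60 °C) gives 20. Partial loss of acetate during this coupling is of no consequence because step 11 removes the acetates anyway.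

**Step 8.** The boron chelate makes O1 a better leaving group, so reversible heterolysis of C2–O1 with loss of configuration at C2 is conceivable. Cleavage of the O5 methyl ether may also stall below the temperature at which ring C is safe.

The fallback separates the two cleavage types and avoids boron. It sets out from 15 and returns at 16. Dilute HCl in MeOH at 40 °C removes only the acetals and gives (2S)-6-bromo-7-hydroxy-2-(4-hydroxyphenyl)-5-methoxy-2,3-dihydro-4H-chromen-4-one F7. MgI2 etherate in THF then removes the peri methyl group of F7 through a magnesium chelate and gives 16.

**Step 4.** Bromination may occur para to the free hydroxyl, at the carbon between the two ether oxygens, which would lead to the C8 series; ring B may also be brominated.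

The fallback fixes the halogen position by symmetry. It sets out from 3 and returns at 10. Bromination of 3, whose two open ring positions are equivalent, gives 1-[3-bromo-2,6-dihydroxy-4-(methoxymethoxy)phenyl]ethan-1-one F8. Methylation with one equivalent of MeI and K2CO3 should take place at the more acidic, bromine-flanked phenol and give 1-[3-bromo-6-hydroxy-2-methoxy-4-(methoxymethoxy)phenyl]ethan-1-one F9 (the isomeric ether, if formed, is separable). Mitsunobu etherification of F9 with 5 gives 10.

## Further compounds

F1 | step 7 | (2E)-3-(dimethylamino)-1-[2,6-dihydroxy-4-(methoxymethoxy)phenyl]prop-2-en-1-one | CN(C)/C=C/C(=O)c1c(O)cc(OCOC)cc1O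
F2 | step 7 | 5-hydroxy-7-(methoxymethoxy)-4H-chromen-4-one | O=C1C=COc2cc(OCOC)cc(O)c12
F3 | step 7 | 6-bromo-5-hydroxy-7-(methoxymethoxy)-4H-chromen-4-one | O=C1C=COc2cc(OCOC)c(Br)c(O)c12
F4 | step 7 | 6-bromo-5-methoxy-7-(methoxymethoxy)-4H-chromen-4-one | O=C1C=COc2cc(OCOC)c(Br)c(OC)c12
F5 | step 10 | 2-[(1E,3S)-3,7-dimethylocta-1,6-dien-1-yl]-2H-1,3,2-benzodioxaborole | CC(C)=CCC[C@H](C)/C=C/B1Oc2ccccc2O1
F6 | step 10 | 2-[(1E,3S)-3,7-dimethylocta-1,6-dien-1-yl]-4,4,5,5-tetramethyl-1,3,2-dioxaborolane | CC(C)=CCC[C@H](C)/C=C/B1OC(C)(C)C(C)(C)O1
F7 | step 8 | (2S)-6-bromo-7-hydroxy-2-(4-hydroxyphenyl)-5-methoxy-2,3-dihydro-4H-chromen-4-one | COc1c(Br)c(O)cc2c1C(=O)C[C@@H](c1ccc(O)cc1)O2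
F8 | step 4 | 1-[3-bromo-2,6-dihydroxy-4-(methoxymethoxy)phenyl]ethan-1-one | CC(=O)c1c(O)c(Br)c(OCOC)cc1O
F9 | step 4 | 1-[3-bromo-6-hydroxy-2-methoxy-4-(methoxymethoxy)phenyl]ethan-1-one | CC(=O)c1c(OC)c(Br)c(OCOC)cc1O
A1 | alternative 1 | (2S)-4-[(tert-butyldimethylsilyl)oxy]-6-[(1E,3S)-3,7-dimethylocta-1,6-dien-1-yl]-5,7-bis(methoxymethoxy)-2-[4-(methoxymethoxy)phenyl]-3,4-dihydro-2H-chromene (C4 configuration undefined) | CC(C)=CCC[C@H](C)/C=C/c1c(OCOC)cc2c(c1OCOC)C(O[Si](C)(C)C(C)(C)C)C[C@@H](c1ccc(OCOC)cc1)O2
A2 | alternative 2 | (2R)-6-bromo-5,7-dimethoxy-2-[4-(pivaloyloxy)phenyl]-2H-chromene-3-carbaldehyde | COc1cc2c(c(OC)c1Br)C=C(C=O)[C@@H](c1ccc(OC(=O)C(C)(C)C)cc1)O2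
A3 | alternative 3 | (2S)-2-{4-[(tert-butyldimethylsilyl)oxy]phenyl}-6-[(1E,3S)-3,7-dimethylocta-1,6-dien-1-yl]-5-hydroxy-7-[(triisopropylsilyl)oxy]-2,3-dihydro-4H-chromen-4-one | CC(C)=CCC[C@H](C)/C=C/c1c(O[Si](C(C)C)(C(C)C)C(C)C)cc2c(c1O)C(=O)C[C@@H](c1ccc(O[Si](C)(C)C(C)(C)C)cc1)O2
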